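**Structural features**

The target, 4-bromo-3-butyl-5-(dibromomethylene)furan-2(5H)-one, has one ring only: a butenolide in which O1 links the lactone carbonyl C2 to C5. C3 carries the n-butyl chain, C4 a bromine, and C5 an exocyclic CBr2 group. There is no stereocentre and no stereogenic double bond, because the exocyclic carbon bears two bromines, so the problems are regiochemical and chemoselective only. The C3=C4 and C5=CBr2 double bonds are cross-conjugated through the lactone. C4–Br is a vinylogous acyl bromide and C5–O1 is an enol-ester bond, so the finished molecule is fragile toward nucleophiles, amines, strong base and reducing metals. The real difficulty is to place three bromines on two different carbons at the right oxidation level, with the butyl group unambiguously beside the carbonyl and its allylic CH2 left unbrominated. The key step exploits the fact that C2(=O)–C3(Bu)=C4(X)–C5 is a contiguous four-carbon unit whose two ends are both bonded to O1. If C2 and C5 are joined to each other instead, the unit becomes a cyclobutenone ring with O1 as a hydroxyl on C5. Such cyclobutenones are available with fully defined substitution from a squaric ester, X being the alkoxy group that later becomes the C4 bromine.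

**Logic of the disconnections**

12 to 10 and 11: the C4–Br bond is cut first. C4 is the β-carbon of the unsaturated lactone, so its bromide is the equivalent of an enolic hydroxyl. Going back to 10 removes the most electrophilic halogen and leaves a vinylogous acid that is much less sensitive. The forward step must exchange OH for Br at an sp2 carbon under acidic, non-nucleophilic conditions that spare the CBr2 enol lactone; the bromine comes from 11.

10 to 9: the O–H bond is traded for an O–isopropyl bond. The alkyl group is a spectator needed further back, where it differentiates the two carbonyls of the four-membered ring. The gain in simplicity is small. The demand is a dealkylation that attacks the secondary alkyl carbon and not the ring.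

9 to 8: the exocyclic C5=C bond is returned to a C5–O(acetyl) bond and a C–H bond. This gives a saturated C5 bearing a leaving group and a CHBr2 group, which is what an oxidative ring expansion delivers, and it lets both exocyclic bromines travel on one carbon. The forward elimination must outrun acyl transfer to the base. The C5 stereocentre of 8 is of no consequence because it vanishes here.

8 to 6 and 7: the O1–C2 and C5–O(acetyl) bonds are cut and C2 is rejoined to C5. The heterocycle with four differently substituted carbons becomes a four-membered carbocycle whose substitution follows from the order of two carbonyl additions. The forward step requires that 7 break the carbinol–carbonyl bond of 6 and no other bond at the carbinol carbon. It must also run below the temperature at which 6 opens thermally.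

6 to 4 and 5: the bond between the carbinol carbon and the CHBr2 carbon is cut. 5 supplies one carbon with both bromines already on it, and 4 is the electrophile. The metallated form of 5 is a thermally labile carbenoid. It must add only to the carbonyl of 4 that is not part of the vinylogous ester, and the alkoxide must be protonated cold.

4 to 1 and 2 (through 3): the C–butyl bond is cut. 4 goes back to 3, the adduct of 2 with one carbonyl of symmetrical 1, followed by acid-induced loss of propan-2-ol. Both starting materials are commercial, and the symmetry of 1 removes any regiochemical question. The demands are mono-addition at low temperature and a clean carbonyl transposition.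

**Other disconnections considered**

Alternative 1: The lactone carbonyl oxygen and the C5 oxygen are both traced to dioxygen, so the butenolide is seen as an oxidised furan, 3-bromo-4-butyl-2-methylfuran A1.
- Forward key step: singlet oxygen adds across the two α-carbons of A1. A hindered amine (iPr2NEt) then removes the only bridgehead hydrogen in a Kornblum–DeLaMare-type fragmentation, giving 4-bromo-3-butyl-5-hydroxy-5-methylfuran-2(5H)-one A2.
- In its favour: bromine at C4 and butyl at C3 are in place before the ring is oxidised, so no OH-to-Br exchange is needed. The single α-hydrogen dictates which carbon becomes the carbonyl. No lead reagent is used.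
- Against it: A1 is a trisubstituted furan with bromine between two different alkyl groups and needs its own regiocontrolled multi-step synthesis. The bromine also makes the furan a poorer partner for electrophilic singlet oxygen. A2 must still be dehydrated to 4-bromo-3-butyl-5-methylenefuran-2(5H)-one A3 and then taken through two bromine addition/dehydrobromination cycles, during which bromination of the butyl allylic CH2 competes.
- Comparison on structure: the alternative is better for the C4 bromine and equal for butyl placement. The chosen plan is better for the exocyclic CBr2, which arrives in one piece from 5.
- Comparison on mechanism: the pericyclic oxygenation is at least as predictable as the fragmentation of step 3. The repeated late brominations are less controlled than the single elimination of step 4.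
- Comparison on step economy: the chosen plan needs six steps from catalogue compounds. The alternative needs about as many after A1 alone, so it is longer overall.

Alternative 2: The C4–C5 and O1–C2 bonds are cut, giving ethyl 3,3-dibromo-2-butylacrylate A4 and tribromoacetaldehyde A5.
- Forward key step: iPrMgCl exchanges the bromine cis to the ester, directed by the ester carbonyl. The α-bromo alkenylmagnesium carbenoid adds to A5, and the magnesium alkoxide closes onto the cis ester to give 4-bromo-3-butyl-5-(tribromomethyl)furan-2(5H)-one A6. One dehydrobromination (C5–H and one bromine of CBr3) would then give 12.
- In its favour: all bromines arrive in the building blocks, the route is convergent, and it needs no protecting group and no late OH-to-Br exchange. It would be about three steps from an α-keto ester.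
- Against it: the metallated carbon carries a bromine and can undergo α-elimination or Fritsch–Buttenberg–Wiechell-type rearrangement. The exchange selectivity between the two geminal bromines rests on chelation alone. A5 donates positive bromine as readily as it accepts carbon nucleophiles, so halophilic attack may outrun carbonyl addition. The alkoxide next to CBr3 may displace bromide instead of lactonising.
- Comparison on structure: the alternative is better, since every halogen is placed without functional-group interchange.
- Comparison on mechanism: the chosen plan is safer, because its regiochemistry is fixed by squarate reactivity and its key step has one dominant pathway. The alternative's C–C bond formation has several competing polar pathways.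
- Comparison on step economy: the alternative is clearly better.

Alternative 3: The C2–C3 and C2–O1 bonds are cut and C2 is traced to CO. The precursor is (E)-3,4-dibromooct-3-en-2-ol A7, reached by anti addition of Br2 to oct-3-yn-2-ol A9.
- Forward key step: zerovalent palladium, for example Pd(PPh3)4, inserts into the C3–Br bond of A7. CO inserts, and the cis hydroxyl captures the acylpalladium to give 4-bromo-3-butyl-5-methylfuran-2(5H)-one A8 with C4–Br retained.
- In its favour: the precursor is short to make, the ring-forming step is catalytic and atom-economical, and the E geometry places the hydroxyl cis to the reacting bromide. Bromine is already at C4.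
- Against it: A7 has two vinylic C–Br bonds, and only hydroxyl proximity distinguishes them. The activated C–Br bond of A8 should insert palladium more readily than either bond of A7, so over-reaction threatens. A8 is at the wrong oxidation level: C5 must be oxidised to a methylene butenolide and the former methyl carbon brominated twice, with chain bromination competing.
- Comparison on structure: the alternative is better for the C4 bromine and equal for butyl placement. It is worse for the CBr2 unit.
- Comparison on mechanism: catalytic carbonylation is attractive, but its site selectivity is less secured than the squarate-derived regiochemistry.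
- Comparison on step economy: the ring is reached in fewer steps than in the chosen plan, but the endgame would make the overall sequence equal or longer.

Key step: step 3

Remark on the chemistry: the target is achiral, so 3, 6 and 8 are carried as racemates. The atom mapping of 6 and 8 was rechecked and needs no correction: in 6 the butyl-bearing carbon is bonded to the ring carbonyl and the alkoxy-bearing carbon to the carbinol, so oxygen insertion puts butyl at C3 and alkoxy at C4 of 8. n-BuLi serves only as the butyl source; the carbenoid from 5 is made with LiN(iPr)2 to avoid bromine–lithium exchange.

Step 1
Reactants: 1 diisopropyl squarate (3,4-diisopropoxycyclobut-3-ene-1,2-dione); 2 n-butyllithium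
Product: 4 3-butyl-4-isopropoxycyclobut-3-ene-1,2-dione, via 4-butyl-4-hydroxy-2,3-diisopropoxycyclobut-2-en-1-one 3 (not isolated)
Conditions: n-BuLi, THF, −78 °C; 1 M HCl quench; crude in CH2Cl2, 12 M HCl (cat.), rt
Reagents that add atoms: n-butyllithium [Li]CCCC
Why: Organolithium 1,2-addition to one carbonyl of the symmetrical squarate gives 3, which is carried on crude. Acid then ionises the tertiary hydroxyl, water re-adds at the alkoxy-bearing terminus of the oxygen-stabilised allyl cation, and propan-2-ol is expelled (acid-mediated 1,3-carbonyl transposition), giving the vinylogous ester dione 4 with no stereocentre.

Step 2
Reactants: 4 3-butyl-4-isopropoxycyclobut-3-ene-1,2-dione; 5 dibromomethane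
Product: 6 2-butyl-4-(dibromomethyl)-4-hydroxy-3-isopropoxycyclobut-2-en-1-one (racemic)
Conditions: CH2Br2, LiN(iPr)2, THF, −90 °C; add 4, −90 °C; AcOH quench at −90 °C
Reagents that add atoms: dibromomethane BrCBr
Why: Amide deprotonation of CH2Br2 gives the carbenoid LiCHBr2, a hard nucleophile that should add 1,2 to the ketone-like carbonyl of 4 (the one flanked by the alkoxy-bearing carbon), because the other carbonyl is deactivated as a vinylogous ester. Protonation at −90 °C prevents the lithium alkoxide from displacing bromide (Darzens-type closure) or opening the ring; the new carbinol centre is racemic and is not kept in the target.

Step 3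
Reactants: 6 2-butyl-4-(dibromomethyl)-4-hydroxy-3-isopropoxycyclobut-2-en-1-one; 7 lead tetraacetate
Product: 8 5-acetoxy-3-butyl-5-(dibromomethyl)-4-isopropoxyfuran-2(5H)-one (racemic)
Conditions: Pb(OAc)4, toluene, rt, dark
Reagents that add atoms: lead tetraacetate CC(=O)O[Pb](OC(C)=O)(OC(C)=O)OC(C)=O
Why: Ligand exchange turns the tertiary hydroxyl of 6 into a lead alkoxide, and loss of lead (tetravalent to divalent overall) generates oxygen-centred radical character at the carbinol oxygen. β-Scission of the bond between the carbinol carbon and the ring carbonyl follows, because it releases the cyclobutene strain, makes a conjugated ketone and gives a comparatively stable acyl radical held cis to that ketone by the C(Bu)=C(OiPr) bond. The acyl carbon then bonds to the ketone oxygen in a 5-endo-trig closure (the former hydroxyl oxygen becomes O1 and the O1–C2 bond forms), and the allylic α-oxy radical at C5 is oxidised to the cation and captured by acetate. The closest known reaction type is the Pb(OAc)4-mediated oxidative ring expansion of squarate-derived 4-hydroxycyclobutenones to 5-acetoxyfuran-2(5H)-ones; only the dibromomethyl substituent is new to it. The single new stereocentre, C5, arises from acetate addition to a planar intermediate with nothing to bias either face, so 8 is racemic, which is harmless because step 4 removes the centre. The selectivity needed is cleavage of the carbinol–acyl bond over the carbinol–vinyl and carbinol–CHBr2 bonds: a vinyl radical is prohibitive, and expulsion of the dibromomethyl radical would leave the ring strain in place, so ring cleavage should win. Room temperature and exclusion of light keep the thermal electrocyclic opening of 6 and C–Br homolysis out of play.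

Step 4
Reactants: 8 5-acetoxy-3-butyl-5-(dibromomethyl)-4-isopropoxyfuran-2(5H)-one
Product: 9 3-butyl-5-(dibromomethylene)-4-isopropoxyfuran-2(5H)-one
Conditions: DBU, CH2Cl2, −20 → 0 °C
Reagents that add atoms: none
Why: E1cB-type β-elimination: the CHBr2 hydrogen is acidified by two bromines and the C5 acetate is a good leaving group, so the amidine base should give the exocyclic enol-lactone alkene, which has no geometry because both substituents are bromine. With alkoxy still at C4 the ring is a poorer acceptor for the base than the final product would be.

Step 5
Reactants: 9 3-butyl-5-(dibromomethylene)-4-isopropoxyfuran-2(5H)-one
Product: 10 3-butyl-5-(dibromomethylene)-4-hydroxyfuran-2(5H)-one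
Conditions: BCl3, CH2Cl2, −78 → 0 °C; H2O
Reagents that add atoms: none
Why: Lewis-acid O-dealkylation of a secondary alkyl ether: BCl3 coordinates the vinylogous ester, chloride removes the isopropyl group as 2-chloropropane, and hydrolysis of the boron enolate frees the tetronic acid. Vinylic bromides and the enol lactone are not expected to react with BCl3 at this temperature.

Step 6
Reactants: 10 3-butyl-5-(dibromomethylene)-4-hydroxyfuran-2(5H)-one; 11 oxalyl bromide
Product: 12 4-bromo-3-butyl-5-(dibromomethylene)furan-2(5H)-one (target)
Conditions: (COBr)2, DMF (cat.), CH2Cl2, 0 °C → rt
Reagents that add atoms: oxalyl bromide O=C(Br)C(=O)Br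
Why: Vilsmeier–Haack-type deoxybromination of a vinylogous acid: the bromoiminium salt formed from (COBr)2 and DMF O-activates the C4 enol, and bromide substitutes at C4 by addition–elimination, the standard conversion of tetronic acids into 4-bromofuran-2(5H)-ones. The acidic, non-nucleophilic medium suits the sensitive product.

**Compound list**

1 | diisopropyl squarate (3,4-diisopropoxycyclobut-3-ene-1,2-dione) | CC(C)OC1=C(OC(C)C)C(=O)C1=O | starting material
2 | n-butyllithium | [Li]CCCC | starting material
3 | 4-butyl-4-hydroxy-2,3-diisopropoxycyclobut-2-en-1-one (racemic) | CCCCC1(O)C(OC(C)C)=C(OC(C)C)C1=O | intermediate
4 | 3-butyl-4-isopropoxycyclobut-3-ene-1,2-dione | CCCCC1=C(OC(C)C)C(=O)C1=O | intermediate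
5 | dibromomethane | BrCBr | starting material
6 | 2-butyl-4-(dibromomethyl)-4-hydroxy-3-isopropoxycyclobut-2-en-1-one (racemic) | CCCCC1=C(OC(C)C)C(O)(C(Br)Br)C1=O | intermediate
7 | lead tetraacetate | CC(=O)O[Pb](OC(C)=O)(OC(C)=O)OC(C)=O | starting material
8 | 5-acetoxy-3-butyl-5-(dibromomethyl)-4-isopropoxyfuran-2(5H)-one (racemic) | CCCCC1=C(OC(C)C)C(OC(C)=O)(C(Br)Br)OC1=O | intermediate
9 | 3-butyl-5-(dibromomethylene)-4-isopropoxyfuran-2(5H)-one | CCCCC1=C(OC(C)C)C(=C(Br)Br)OC1=O | intermediate
10 | 3-butyl-5-(dibromomethylene)-4-hydroxyfuran-2(5H)-one | CCCCC1=C(O)C(=C(Br)Br)OC1=O | intermediate
11 | oxalyl bromide | O=C(Br)C(=O)Br | starting material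
12 | 4-bromo-3-butyl-5-(dibromomethylene)furan-2(5H)-one | CCCCC1=C(Br)C(=C(Br)Br)OC1=O | target

**Step count and least certain steps**

Total step count: 6. Longest linear sequence: 6 steps (1 to 12; the route is fully linear).

Step 3 (key step). The oxygen-centred intermediate may fragment on the exocyclic side, expelling the bromine-stabilised dibromomethyl radical and regenerating 4, or it may abstract the CHBr2 hydrogen. Both compete with the strain-driven ring cleavage. The fallback sets out from 6 and avoids radical intermediates. Periodic acid (H5IO6) in aqueous THF should cleave the α-ketol C–C bond in a two-electron Malaprade-type process through the cyclic periodate of the hydrated ring carbonyl. The resulting (Z)-4-oxo-2-enoic acid should close to its ring tautomer, the lactol 3-butyl-5-(dibromomethyl)-5-hydroxy-4-isopropoxyfuran-2(5H)-one F1. Acetylation of the lactol hydroxyl (Ac2O, pyridine, cat. DMAP) would give 8, where the route resumes.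

Step 2. The carbenoid may decompose by α-elimination before it adds, or act as a base toward the vinylogously acidic butyl CH2 of 4. The lithium alkoxide may also displace bromide or trigger ring opening before protonation. The fallback sets out from 4 and brings in the CBr2 carbon as a phosphorus ylide instead of a carbanion. Baeyer–Villiger-type oxidation of the 1,2-dione with a peracid (mCPBA, CH2Cl2) should insert oxygen between the two carbonyls to give 3-butyl-4-isopropoxyfuran-2,5-dione F2. Ramirez dibromo-olefination (CBr4, PPh3) should occur at the anhydride carbonyl flanked by the alkoxy-bearing carbon, the other being a deactivated vinylogous carbonate, and give 9 directly. The route resumes at 9.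

Step 6. Substitution at C4 may be slow because the carbon is flanked by the butyl group and the exocyclic CBr2. O-formylation, or addition of HBr across the exocyclic enol-ether double bond, may then take over. The fallback sets out from 10 and separates activation from substitution. Tf2O with 2,6-lutidine in CH2Cl2 should give 4-butyl-2-(dibromomethylene)-5-oxo-2,5-dihydrofuran-3-yl trifluoromethanesulfonate F3. LiBr in THF should then replace the triflate by addition–elimination at the β-carbon of the lactone, rejoining the route at 12.

Step 5. The Lewis acid may ionise the enol lactone, or add HCl across the electron-rich exocyclic double bond, faster than it removes the secondary alkyl group; dealkylation may also stop short. The fallback sets out from 8, makes no new compound, and replaces the base-then-Lewis-acid sequence by one Brønsted-acid operation. In concentrated H2SO4 (0 °C to gentle warming) the isopropyl group should leave unimolecularly from the O-protonated vinylogous ester, and acetic acid should be lost by the acid-induced enol-lactonisation pathway classically used to close halogenated 4-oxo acids to halomethylene butenolides. This would give 10 directly, where the route resumes.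

**Further compounds**

F1 | step 3 | 3-butyl-5-(dibromomethyl)-5-hydroxy-4-isopropoxyfuran-2(5H)-one (racemic) | CCCCC1=C(OC(C)C)C(O)(C(Br)Br)OC1=O
F2 | step 2 | 3-butyl-4-isopropoxyfuran-2,5-dione | CCCCC1=C(OC(C)C)C(=O)OC1=O
F3 | step 6 | 4-butyl-2-(dibromomethylene)-5-oxo-2,5-dihydrofuran-3-yl trifluoromethanesulfonate | CCCCC1=C(OS(=O)(=O)C(F)(F)F)C(=C(Br)Br)OC1=O
F0 | step 5 | none | none
A1 | alternative 1 | 3-bromo-4-butyl-2-methylfuran | CCCCc1coc(C)c1Br
A2 | alternative 1 | 4-bromo-3-butyl-5-hydroxy-5-methylfuran-2(5H)-one (racemic) | CCCCC1=C(Br)C(C)(O)OC1=O
A3 | alternative 1 | 4-bromo-3-butyl-5-methylenefuran-2(5H)-one | CCCCC1=C(Br)C(=C)OC1=O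
A4 | alternative 2 | ethyl 3,3-dibromo-2-butylacrylate | CCCCC(=C(Br)Br)C(=O)OCC
A5 | alternative 2 | tribromoacetaldehyde | O=CC(Br)(Br)Br
A6 | alternative 2 | 4-bromo-3-butyl-5-(tribromomethyl)furan-2(5H)-one (racemic) | CCCCC1=C(Br)C(C(Br)(Br)Br)OC1=O
A7 | alternative 3 | (E)-3,4-dibromooct-3-en-2-ol (racemic) | CCCC/C(Br)=C(Br)/C(C)O
A8 | alternative 3 | 4-bromo-3-butyl-5-methylfuran-2(5H)-one (racemic) | CCCCC1=C(Br)C(C)OC1=O
A9 | alternative 3 | oct-3-yn-2-ol (racemic) | CCCCC#CC(C)O
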